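**Plan**

1. The target is an oxane (O1, C2–C6) with the acrylic acid on C2 and the homofarnesyl chain on C5. Its (2R,5R) descriptors correspond to the 2,5-cis isomer, which has one substituent axial and is the less stable one, so C2 has to be set kinetically.
2. Feature used: the ring bond O1–C2 is an allylic C–O bond, because C2 sits next to the carbon that carries both the exocyclic CH2 and the carboxyl group. Cutting O1–C2 gives a 2-(methoxycarbonyl)allyl cation equivalent (a Morita–Baylis–Hillman carbonate) and the C6 hydroxyl.
3. Further cuts: C2–C(acrylate) (aldehyde plus methyl acrylate), C1'–C2' of the chain (chiral C5 Grignard reagent plus (2E,6E)-farnesyl bromide), and C5–C6 (auxiliary-controlled hydroxymethylation of a pent-4-enoyl imide).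
4. Forward order: imide, hydroxymethylation, silyl ether, bromide, chain coupling, hydroboration and oxidation, Morita–Baylis–Hillman reaction, carbonate, desilylation, closure of the only ring, ester hydrolysis.
5. Stereochemistry: C5 comes from the (S)-4-benzyl oxazolidinone auxiliary (step 2). C2 comes from the chiral ligand in a stereoconvergent palladium-catalysed ring closure that takes both carbinol epimers to one configuration. The (E)-alkenes are carried in intact from farnesyl bromide.

Key step: step 12

Assumption: the (R,R) enantiomer of the DACH-phenyl Trost ligand is taken to be the one that steers the alkoxide to the allyl face giving (2R); I could not fix this sense from first principles, both enantiomers are commercial, and the antipode replaces it without other change if a trial run shows the opposite sense.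

**Route**

Step 1
Reactants: 1 (4S)-4-benzyl-1,3-oxazolidin-2-one; 2 pent-4-enoyl chloride
Product: 3 (4S)-4-benzyl-3-(pent-4-enoyl)-1,3-oxazolidin-2-one
Conditions: Et3N, DMAP (10 mol%), CH2Cl2, 0 °C → rt
Reagents that add atoms: none
Why: DMAP-catalysed N-acylation of the oxazolidinone by the acid chloride (acyl transfer) is routine and leaves the auxiliary stereocenter untouched.

Step 2
Reactants: 3
Product: 5 (4S)-4-benzyl-3-[(2R)-2-(hydroxymethyl)pent-4-enoyl]-1,3-oxazolidin-2-one, via titanium enolate 4 (not isolated)
Conditions: TiCl4, iPr2NEt, CH2Cl2, 0 °C; then 1,3,5-trioxane, TiCl4, 0 °C; aq NH4Cl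
Reagents that add atoms: 1,3,5-trioxane (C1OCOCO1)
Why: Evans titanium-enolate hydroxymethylation, in which the chelated (Z)-enolate 4 is attacked by TiCl4-activated formaldehyde on the face opposite the benzyl group, fixing the future C5 as (2R) in 5 (it becomes (5R) in the target).

Step 3
Reactants: 5
Product: 6 (4S)-4-benzyl-3-[(2R)-2-({[tert-butyl(dimethyl)silyl]oxy}methyl)pent-4-enoyl]-1,3-oxazolidin-2-one
Conditions: TBSCl, imidazole, CH2Cl2, rt
Reagents that add atoms: tert-butyldimethylsilyl chloride (CC(C)(C)[Si](C)(C)Cl)
Why: Standard silylation of a primary alcohol, which marks this CH2O arm as the future ring oxygen (C6–O1) and keeps the two CH2O arms distinct after step 4.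

Step 4
Reactants: 6
Product: 7 (2S)-2-({[tert-butyl(dimethyl)silyl]oxy}methyl)pent-4-en-1-ol
Conditions: LiBH4, MeOH (1 equiv), Et2O, 0 °C
Reagents that add atoms: none
Why: Reductive cleavage of the N-acyl oxazolidinone by LiBH4 gives the primary alcohol and frees the auxiliary without touching the stereocenter (the change from R to S is only a change of CIP priorities).

Step 5
Reactants: 7
Product: 8 {[(2R)-2-(bromomethyl)pent-4-en-1-yl]oxy}(tert-butyl)dimethylsilane
Conditions: CBr4, PPh3, 2,6-lutidine, CH2Cl2, 0 °C
Reagents that add atoms: carbon tetrabromide (BrC(Br)(Br)Br)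
Why: Appel bromination (SN2 at a primary carbon) under lutidine buffering is mild enough for the silyl ether and the terminal alkene and does not involve the stereocenter.

Step 6
Reactants: 8; 9 (2E,6E)-farnesyl bromide [(2E,6E)-1-bromo-3,7,11-trimethyldodeca-2,6,10-triene]
Product: 11 tert-butyl(dimethyl){[(2R,5E,9E)-6,10,14-trimethyl-2-(prop-2-en-1-yl)pentadeca-5,9,13-trien-1-yl]oxy}silane, via Grignard reagent 10 (not isolated)
Conditions: Mg, THF, rt; then 9, Li2CuCl4 (3 mol%), THF, −78 → 0 °C
Reagents that add atoms: none
Why: Copper-catalysed Grignard–allylic halide cross-coupling (Kochi–Schlosser type), in which the alkylcuprate formed from 10 displaces bromide at the primary allylic carbon of 9 in the SN2 sense because γ-attack would build a quaternary centre, so the (E)-alkenes are carried through unchanged.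

Step 7
Reactants: 11
Product: 13 (4R,7E,11E)-4-({[tert-butyl(dimethyl)silyl]oxy}methyl)-8,12,16-trimethylheptadeca-7,11,15-trien-1-ol, via B-alkyl borane 12 (not isolated)
Conditions: 9-BBN, THF, 0 °C → rt; then NaOH, H2O2, 0 °C → rt
Reagents that add atoms: hydrogen peroxide (OO)
Why: Hydroboration–oxidation with 9-BBN is anti-Markovnikov and, for steric reasons, selective for the monosubstituted terminal alkene over the three trisubstituted ones.

Step 8
Reactants: 13
Product: 14 (4R,7E,11E)-4-({[tert-butyl(dimethyl)silyl]oxy}methyl)-8,12,16-trimethylheptadeca-7,11,15-trienal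
Conditions: TEMPO (10 mol%), PhI(OAc)2, CH2Cl2, rt
Reagents that add atoms: none
Why: TEMPO/PhI(OAc)2 oxidation (oxoammonium mechanism) stops at the aldehyde and spares the trisubstituted alkenes and the silyl ether.

Step 9
Reactants: 14; 15 methyl acrylate
Product: 16 methyl (6R,9E,13E)-6-({[tert-butyl(dimethyl)silyl]oxy}methyl)-3-hydroxy-10,14,18-trimethyl-2-methylidenenonadeca-9,13,17-trienoate (mixture of C3 epimers)
Conditions: 15 (5 equiv, neat), quinuclidine (0.5 equiv), MeOH (1 equiv), rt
Reagents that add atoms: none
Why: Morita–Baylis–Hillman reaction (amine conjugate addition, aldol addition of the ammonium enolate, methanol-assisted proton transfer and elimination), in which the new carbinol centre forms without control, as intended, because step 12 erases it.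

Step 10
Reactants: 16
Product: 17 methyl (6R,9E,13E)-6-({[tert-butyl(dimethyl)silyl]oxy}methyl)-3-[(methoxycarbonyl)oxy]-10,14,18-trimethyl-2-methylidenenonadeca-9,13,17-trienoate (mixture of C3 epimers)
Conditions: ClCO2Me, pyridine, CH2Cl2, 0 °C
Reagents that add atoms: methyl chloroformate (COC(=O)Cl)
Why: O-acylation of the secondary allylic alcohol with methyl chloroformate turns it into the leaving group for palladium, and pyridine at 0 °C is too weak a Lewis base to trigger allylic transposition.

Step 11
Reactants: 17
Product: 18 methyl (6R,9E,13E)-6-(hydroxymethyl)-3-[(methoxycarbonyl)oxy]-10,14,18-trimethyl-2-methylidenenonadeca-9,13,17-trienoate (mixture of C3 epimers)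
Conditions: HF·pyridine, THF, 0 °C → rt
Reagents that add atoms: none
Why: Fluoride-mediated desilylation with buffered HF·pyridine removes the primary TBS ether and is compatible with the allylic carbonate, the acrylate and the trisubstituted alkenes.

Step 12
Reactants: 18
Product: 20 methyl 2-[(2R,5R)-5-[(3E,7E)-4,8,12-trimethyltrideca-3,7,11-trien-1-yl]oxan-2-yl]prop-2-enoate, via allylpalladium cation 19 (not isolated)
Conditions: Pd2(dba)3·CHCl3 (2.5 mol%), (R,R)-DACH-phenyl Trost ligand (7.5 mol%), degassed CH2Cl2 (0.02 M), rt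
Reagents that add atoms: none
Why: Zerovalent palladium ionizes either C3 epimer of 18 with loss of methyl carbonate (which gives CO2 and methoxide, the base that frees the C6 alkoxide), so both epimers funnel into one 2-(methoxycarbonyl)allyl palladium cation 19 whose diastereomeric faces interconvert fast by η3–η1–η3 slippage at its unsubstituted CH2 terminus. The closest known reaction type is the Tsuji–Trost asymmetric allylic etherification in its dynamic kinetic form, known for Morita–Baylis–Hillman carbonates with oxygen nucleophiles and for ligand-controlled oxane closure by tethered alcohols. The oxane closes in the 6-exo mode by attack of the alkoxide on the substituted allyl terminus anti to palladium, the alternative attack at the CH2 terminus being an 8-endo closure that the tether length disfavours. The new stereocenter C2 is set by the chiral pocket of the ligand (catalyst control under Curtin–Hammett conditions) and not by C5, which is essential because the (2R,5R) product is the cis isomer with one axial substituent that the substrate alone would not favour. The step therefore needs face selectivity at C2 against a small substrate bias, which should be attainable because C5 is remote (a 1,4 relationship with only a chair-type equatorial preference to overcome), and branched regioselectivity, which the ring size secures. The product ether is not re-ionized by the catalyst, so the kinetic cis selectivity should be preserved.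

Step 13
Reactants: 20
Product: 22 rhopaloic acid B [2-[(2R,5R)-5-[(3E,7E)-4,8,12-trimethyltrideca-3,7,11-trien-1-yl]oxan-2-yl]prop-2-enoic acid], via lithium carboxylate 21 (not isolated)
Conditions: LiOH·H2O, THF/H2O (3:1), 0 °C → rt; then 0.5 M HCl to pH 3, 0 °C
Reagents that add atoms: lithium hydroxide ([Li+].[OH-])
Why: Saponification of the methyl ester (acyl substitution by hydroxide) should leave the cis configuration intact because C2 bears no readily removable proton, and the low temperature and absence of methanol limit conjugate addition to the acrylate.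

**Compound list**

1 | (4S)-4-benzyl-1,3-oxazolidin-2-one | O=C1N[C@@H](Cc2ccccc2)CO1 | starting material
2 | pent-4-enoyl chloride | C=CCCC(=O)Cl | starting material
3 | (4S)-4-benzyl-3-(pent-4-enoyl)-1,3-oxazolidin-2-one | C=CCCC(=O)N1[C@@H](Cc2ccccc2)COC1=O | intermediate
4 | trichlorotitanium (Z)-enolate of 3 | C=CC/C=C(\O[Ti](Cl)(Cl)Cl)N1[C@@H](Cc2ccccc2)COC1=O | intermediate
5 | (4S)-4-benzyl-3-[(2R)-2-(hydroxymethyl)pent-4-enoyl]-1,3-oxazolidin-2-one | C=CC[C@@H](C(=O)N1[C@@H](Cc2ccccc2)COC1=O)CO | intermediate
6 | (4S)-4-benzyl-3-[(2R)-2-({[tert-butyl(dimethyl)silyl]oxy}methyl)pent-4-enoyl]-1,3-oxazolidin-2-one | C=CC[C@@H](C(=O)N1[C@@H](Cc2ccccc2)COC1=O)CO[Si](C)(C)C(C)(C)C | intermediate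
7 | (2S)-2-({[tert-butyl(dimethyl)silyl]oxy}methyl)pent-4-en-1-ol | C=CC[C@@H](CO)CO[Si](C)(C)C(C)(C)C | intermediate
8 | {[(2R)-2-(bromomethyl)pent-4-en-1-yl]oxy}(tert-butyl)dimethylsilane | C=CC[C@@H](CBr)CO[Si](C)(C)C(C)(C)C | intermediate
9 | (2E,6E)-1-bromo-3,7,11-trimethyldodeca-2,6,10-triene (farnesyl bromide) | BrC/C=C(\C)CC/C=C(\C)CCC=C(C)C | starting material
10 | {(2R)-2-({[tert-butyl(dimethyl)silyl]oxy}methyl)pent-4-en-1-yl}magnesium bromide | C=CC[C@@H](C[Mg]Br)CO[Si](C)(C)C(C)(C)C | intermediate
11 | tert-butyl(dimethyl){[(2R,5E,9E)-6,10,14-trimethyl-2-(prop-2-en-1-yl)pentadeca-5,9,13-trien-1-yl]oxy}silane | C=CC[C@@H](CC/C=C(\C)CC/C=C(\C)CCC=C(C)C)CO[Si](C)(C)C(C)(C)C | intermediate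
12 | 9-[(4S,7E,11E)-4-({[tert-butyl(dimethyl)silyl]oxy}methyl)-8,12,16-trimethylheptadeca-7,11,15-trien-1-yl]-9-borabicyclo[3.3.1]nonane | B1(C2CCCC1CCC2)CCC[C@@H](CC/C=C(\C)CC/C=C(\C)CCC=C(C)C)CO[Si](C)(C)C(C)(C)C | intermediate
13 | (4R,7E,11E)-4-({[tert-butyl(dimethyl)silyl]oxy}methyl)-8,12,16-trimethylheptadeca-7,11,15-trien-1-ol | OCCC[C@@H](CC/C=C(\C)CC/C=C(\C)CCC=C(C)C)CO[Si](C)(C)C(C)(C)C | intermediate
14 | (4R,7E,11E)-4-({[tert-butyl(dimethyl)silyl]oxy}methyl)-8,12,16-trimethylheptadeca-7,11,15-trienal | O=CCC[C@@H](CC/C=C(\C)CC/C=C(\C)CCC=C(C)C)CO[Si](C)(C)C(C)(C)C | intermediate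
15 | methyl acrylate | C=CC(=O)OC | starting material
16 | methyl (6R,9E,13E)-6-({[tert-butyl(dimethyl)silyl]oxy}methyl)-3-hydroxy-10,14,18-trimethyl-2-methylidenenonadeca-9,13,17-trienoate (C3 epimers) | C=C(C(=O)OC)C(O)CC[C@@H](CC/C=C(\C)CC/C=C(\C)CCC=C(C)C)CO[Si](C)(C)C(C)(C)C | intermediate
17 | methyl (6R,9E,13E)-6-({[tert-butyl(dimethyl)silyl]oxy}methyl)-3-[(methoxycarbonyl)oxy]-10,14,18-trimethyl-2-methylidenenonadeca-9,13,17-trienoate (C3 epimers) | C=C(C(=O)OC)C(OC(=O)OC)CC[C@@H](CC/C=C(\C)CC/C=C(\C)CCC=C(C)C)CO[Si](C)(C)C(C)(C)C | intermediate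
18 | methyl (6R,9E,13E)-6-(hydroxymethyl)-3-[(methoxycarbonyl)oxy]-10,14,18-trimethyl-2-methylidenenonadeca-9,13,17-trienoate (C3 epimers) | C=C(C(=O)OC)C(OC(=O)OC)CC[C@@H](CC/C=C(\C)CC/C=C(\C)CCC=C(C)C)CO | intermediate
19 | 2-(methoxycarbonyl)allyl palladium cation derived from 18 (drawn in its η1 form bound at CH2; bisphosphine ligand and methyl carbonate counter-ion omitted) | COC(=O)C(C[Pd+])=CCC[C@@H](CC/C=C(\C)CC/C=C(\C)CCC=C(C)C)CO | intermediate
20 | methyl 2-[(2R,5R)-5-[(3E,7E)-4,8,12-trimethyltrideca-3,7,11-trien-1-yl]oxan-2-yl]prop-2-enoate | C=C(C(=O)OC)[C@H]1CC[C@@H](CC/C=C(\C)CC/C=C(\C)CCC=C(C)C)CO1 | intermediate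
21 | lithium 2-[(2R,5R)-5-[(3E,7E)-4,8,12-trimethyltrideca-3,7,11-trien-1-yl]oxan-2-yl]prop-2-enoate | C=C(C(=O)[O-])[C@H]1CC[C@@H](CC/C=C(\C)CC/C=C(\C)CCC=C(C)C)CO1.[Li+] | intermediate
22 | rhopaloic acid B, 2-[(2R,5R)-5-[(3E,7E)-4,8,12-trimethyltrideca-3,7,11-trien-1-yl]oxan-2-yl]prop-2-enoic acid | C=C(C(=O)O)[C@H]1CC[C@@H](CC/C=C(\C)CC/C=C(\C)CCC=C(C)C)CO1 | target

**Totals**

Total step count: 13. Longest linear sequence: 13 steps (from 1 and 2; 9 and 15 enter as commercial materials).

**Steps most likely to fail**

Step 12. The ligand may not override the substrate's preference for the diequatorial, 2,5-trans mode of closure, or the alkoxide may capture the allyl complex before its faces have equilibrated; either would erode the cis selectivity, and β-hydride loss from the allyl complex to a dienoate could compete. The fallback gives up the stereoconvergent closure and sets C2 before the ring is formed. It sets out from aldehyde 14. A β-isocupreidine-catalysed asymmetric Morita–Baylis–Hillman reaction with 1,1,1,3,3,3-hexafluoroisopropyl acrylate (DMF, −55 °C), whose sense I recall as (R) but have not verified, should give the hexafluoroisopropyl (3R)-hydroxy ester F1. Methanolysis (MeOH, Et3N) should give the (3R)-methyl ester F2, and HF·pyridine the (3R)-diol F3. Selective sulfonylation of the primary hydroxyl (TsCl, pyridine, 0 °C) should give the primary tosylate F4. NaH in THF then closes the ring by Williamson etherification at C6 (6-exo-tet, C2 retained), and the route is rejoined at 20.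

Step 6. The cuprate may attack the γ-carbon of the allylic bromide to give the branched isomer, the (E)-geometry may be lost through allylcopper isomerization, or Wurtz-type homocoupling may consume the Grignard reagent. The fallback replaces the organocopper coupling by sulfone-anion alkylation and sets out from bromide 8. Displacement with PhSO2Na (DMF, 60 °C) should give the phenyl sulfone F5. Deprotonation (n-BuLi, THF/DMPU, −78 °C) and alkylation with 9 should give the farnesylated sulfone F6, as a mixture at the sulfonyl carbon that is of no consequence. Reductive desulfonylation (sodium amalgam, Na(Hg), Na2HPO4, MeOH/THF, −20 °C) returns to the route at 11.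

Step 9. Addition to the lipophilic, enolizable aldehyde may be slow or incomplete, with aldol self-condensation and acrylate oligomerization competing over the long reaction time. The fallback pre-forms the nucleophile and sets out from 14. Hydroalumination of methyl propiolate with DIBAL-H in the presence of NMO (THF, 0 °C) gives the α-(methoxycarbonyl)vinyl alane, which adds to 14 (0 °C → rt, vinylalumination) and returns to the route directly at 16. It passes through no new isolated compound (entry F0).

**Further compounds**

F1 | step 12 | 1,1,1,3,3,3-hexafluoropropan-2-yl (3R,6R,9E,13E)-6-({[tert-butyl(dimethyl)silyl]oxy}methyl)-3-hydroxy-10,14,18-trimethyl-2-methylidenenonadeca-9,13,17-trienoate | C=C(C(=O)OC(C(F)(F)F)C(F)(F)F)[C@H](O)CC[C@@H](CC/C=C(\C)CC/C=C(\C)CCC=C(C)C)CO[Si](C)(C)C(C)(C)C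
F2 | step 12 | methyl (3R,6R,9E,13E)-6-({[tert-butyl(dimethyl)silyl]oxy}methyl)-3-hydroxy-10,14,18-trimethyl-2-methylidenenonadeca-9,13,17-trienoate | C=C(C(=O)OC)[C@H](O)CC[C@@H](CC/C=C(\C)CC/C=C(\C)CCC=C(C)C)CO[Si](C)(C)C(C)(C)C
F3 | step 12 | methyl (3R,6R,9E,13E)-3-hydroxy-6-(hydroxymethyl)-10,14,18-trimethyl-2-methylidenenonadeca-9,13,17-trienoate | C=C(C(=O)OC)[C@H](O)CC[C@@H](CC/C=C(\C)CC/C=C(\C)CCC=C(C)C)CO
F4 | step 12 | methyl (3R,6R,9E,13E)-3-hydroxy-10,14,18-trimethyl-2-methylidene-6-{[(4-methylbenzenesulfonyl)oxy]methyl}nonadeca-9,13,17-trienoate | C=C(C(=O)OC)[C@H](O)CC[C@@H](CC/C=C(\C)CC/C=C(\C)CCC=C(C)C)COS(=O)(=O)c1ccc(C)cc1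
F5 | step 6 | {[(2R)-2-[(benzenesulfonyl)methyl]pent-4-en-1-yl]oxy}(tert-butyl)dimethylsilane | C=CC[C@@H](CS(=O)(=O)c1ccccc1)CO[Si](C)(C)C(C)(C)C
F6 | step 6 | tert-butyl(dimethyl){[(2R)-2-[(3E,7E)-1-(benzenesulfonyl)-4,8,12-trimethyltrideca-3,7,11-trien-1-yl]pent-4-en-1-yl]oxy}silane (mixture at the sulfonyl carbon) | C=CC[C@@H](C(C/C=C(\C)CC/C=C(\C)CCC=C(C)C)S(=O)(=O)c1ccccc1)CO[Si](C)(C)C(C)(C)C
F0 | step 9 | none | none
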